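**Retrosynthetic overview**

- The strategy rests on the exocyclic trisubstituted alkene C2=C3′ on ring B of the octalin. Its ring neighbours C1H2 and C3H2 differ only through the remote C4a=C8a alkene, so the Z geometry is written mechanistically: ring B and the alkene are cut back to acetate 10, CO and MeOH by a palladium-catalysed allyl–alkyne cyclisation with carbonylative capture.
- Ring A is bought as 2,2-dimethylcyclohexanone; the butynyl arm is attached by Negishi coupling of an enol triflate. Ring order: ring A, then ring B (step 7), then the 1,2-dioxane (step 18).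
- Acetone dimethylhydrazone is the C5–C6–C1′ linchpin: it is alkylated first by the (Z)-allylic bromide 15 (C1′–C2′) and then by epoxide 23 (C4–C5). The epoxide carries C2 and C3 from a Sharpless epoxidation and a Me3Al opening.
- The dioxane O–C3 bond comes from a C6 hydroperoxy ketal that displaces a C3 mesylate with inversion; C6 is then set by methylation of the peroxycarbenium ion, and C1 is oxidised to the acid last.

Key step: step 7

Remark on locants: C1–C6 run from the carboxyl carbon through the dioxane carbons C3 and C6; C1′–C3′ are the chain carbons from C6 to the bicycle; the bicycle is numbered as an octalin with the gem-dimethyl carbon C5 and the ring-fusion alkene C4a=C8a.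
Assumptions: (E)-but-2-ene-1,4-diol is taken as purchasable, and the two C6 anomers of peroxy ketal 29 are used together, since both give the same peroxycarbenium ion.

**Route**

Step 1
Reactants: 1 2,2-dimethylcyclohexanone; 2 dimethyl carbonate
Product: 3 methyl 3,3-dimethyl-2-oxocyclohexane-1-carboxylate (racemic)
Conditions: NaH, THF, reflux; AcOH work-up
Reagents that add atoms: none
Why: Claisen-type methoxycarbonylation at the only enolisable α-carbon of 1, driven by formation of the β-keto ester enolate.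

Step 2
Reactants: 3 methyl 3,3-dimethyl-2-oxocyclohexane-1-carboxylate
Product: 4 methyl 3,3-dimethyl-2-{[(trifluoromethyl)sulfonyl]oxy}cyclohex-1-ene-1-carboxylate
Conditions: NaH, Et2O, 0 °C; then Tf2O, 0 °C to rt
Reagents that add atoms: trifluoromethanesulfonic anhydride O=S(=O)(OS(=O)(=O)C(F)(F)F)C(F)(F)F
Why: O-sulfonylation of the sodium enolate gives the enol triflate regiospecifically, since the ketone can enolise only toward the ester carbon.

Step 3
Reactants: 4 methyl 3,3-dimethyl-2-{[(trifluoromethyl)sulfonyl]oxy}cyclohex-1-ene-1-carboxylate; 5 (4-bromobut-1-yn-1-yl)trimethylsilane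
Product: 7 methyl 3,3-dimethyl-2-[4-(trimethylsilyl)but-3-yn-1-yl]cyclohex-1-ene-1-carboxylate, via alkylzinc bromide 6 (not isolated)
Conditions: Zn dust, LiCl, THF, 50 °C (from 5); then 4, Pd(OAc)2 (3 mol%), SPhos (6 mol%), THF, 50 °C
Reagents that add atoms: none
Why: Zinc insertion into the primary bromide followed by Negishi sp2–sp3 cross-coupling at the electron-poor enol triflate should work because the bulky biaryl phosphine favours reductive elimination next to the gem-dimethyl carbon over β-hydride loss.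

Step 4
Reactants: 7 methyl 3,3-dimethyl-2-[4-(trimethylsilyl)but-3-yn-1-yl]cyclohex-1-ene-1-carboxylate
Product: 8 {3,3-dimethyl-2-[4-(trimethylsilyl)but-3-yn-1-yl]cyclohex-1-en-1-yl}methanol
Conditions: i-Bu2AlH, CH2Cl2, −78 to 0 °C; aqueous potassium sodium tartrate work-up
Reagents that add atoms: none
Why: i-Bu2AlH 1,2-reduction of the conjugated ester gives the allylic alcohol and leaves the silylalkyne untouched at low temperature.

Step 5
Reactants: 8 {3,3-dimethyl-2-[4-(trimethylsilyl)but-3-yn-1-yl]cyclohex-1-en-1-yl}methanol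
Product: 9 [2-(but-3-yn-1-yl)-3,3-dimethylcyclohex-1-en-1-yl]methanol
Conditions: K2CO3 (cat.), MeOH, rt
Reagents that add atoms: none
Why: Base-catalysed methanolysis of the alkynyl–silicon bond (protodesilylation) frees the terminal alkyne.

Step 6
Reactants: 9 [2-(but-3-yn-1-yl)-3,3-dimethylcyclohex-1-en-1-yl]methanol
Product: 10 [2-(but-3-yn-1-yl)-3,3-dimethylcyclohex-1-en-1-yl]methyl acetate
Conditions: Ac2O, pyridine, DMAP (cat.), CH2Cl2, 0 °C to rt
Reagents that add atoms: acetic anhydride CC(=O)OC(C)=O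
Why: DMAP-catalysed acylation of the primary allylic alcohol gives the ionisable acetate needed for allylpalladium formation.

Step 7
Reactants: 10 [2-(but-3-yn-1-yl)-3,3-dimethylcyclohex-1-en-1-yl]methyl acetate; 11 carbon monoxide; 12 methanol
Product: 13 methyl (2Z)-2-(5,5-dimethyl-3,4,5,6,7,8-hexahydronaphthalen-2(1H)-ylidene)acetate
Conditions: Pd(PPh3)4 (10 mol%), CO (1 atm), MeOH/AcOH 4:1, 45 °C
Reagents that add atoms: none
Why: Zerovalent palladium ionises the allylic acetate of 10 to an allylpalladium acetate whose less hindered CH2 terminus (octalin C1) and palladium add syn across the tethered terminal alkyne, forming C1–C2 and placing palladium on the exocyclic carbon; CO then inserts into the vinyl–palladium bond with retention and methanolysis of the acylpalladium releases 13 and returns the catalyst. The closest known reaction type is the palladium-ene cyclisation of allylic acetates onto alkynes with carbonylative termination, which has the same steric course as the nickel-mediated allyl halide–alkyne–CO coupling that gives (Z)-2,5-dienoates. Ring B closes in the 6-exo-dig mode, and the tetrasubstituted C4a=C8a alkene stays in the ring because ring A holds the allyl unit cis. No stereocentre is formed; the element that is set is the alkene geometry, Z because C1 and the ester carbon enter on the same side of the former triple bond. The step needs cyclisation to outrun direct methoxycarbonylation of the allyl fragment and β-hydride loss, which the two-carbon tether, the low CO pressure and the moderate temperature should secure.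

Step 8
Reactants: 13 methyl (2Z)-2-(5,5-dimethyl-3,4,5,6,7,8-hexahydronaphthalen-2(1H)-ylidene)acetate
Product: 14 (2Z)-2-(5,5-dimethyl-3,4,5,6,7,8-hexahydronaphthalen-2(1H)-ylidene)ethan-1-ol
Conditions: i-Bu2AlH, CH2Cl2, −78 °C; aqueous potassium sodium tartrate work-up
Reagents that add atoms: none
Why: i-Bu2AlH 1,2-reduction of the enoate at low temperature gives the allylic alcohol without base, so the alkene geometry and the skipped diene are not disturbed.

Step 9
Reactants: 14 (2Z)-2-(5,5-dimethyl-3,4,5,6,7,8-hexahydronaphthalen-2(1H)-ylidene)ethan-1-ol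
Product: 15 (2Z)-2-(2-bromoethylidene)-5,5-dimethyl-1,2,3,4,5,6,7,8-octahydronaphthalene
Conditions: CBr4, PPh3, CH2Cl2, −20 to 0 °C
Reagents that add atoms: carbon tetrabromide BrC(Br)(Br)Br
Why: Appel bromination displaces the alkoxyphosphonium ion by SN2 under neutral conditions, so no allyl cation forms and the Z geometry should be kept.

Step 10
Reactants: 15 (2Z)-2-(2-bromoethylidene)-5,5-dimethyl-1,2,3,4,5,6,7,8-octahydronaphthalene; 16 acetone N,N-dimethylhydrazone
Product: 17 (5Z)-5-(5,5-dimethyl-3,4,5,6,7,8-hexahydronaphthalen-2(1H)-ylidene)pentan-2-one N,N-dimethylhydrazone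
Conditions: n-BuLi, THF, −78 to 0 °C (16, 2 equiv); then 15, −78 to 0 °C
Reagents that add atoms: none
Why: Hydrazone (azaenolate) alkylation: the lithium azaenolate attacks the primary allylic bromide by SN2 at carbon, forming C1′–C2′ as the monoalkylated product without touching the alkene geometry.

Step 11
Reactants: 18 (2E)-but-2-ene-1,4-diol
Product: 19 (2E)-4-[(tert-butyldiphenylsilyl)oxy]but-2-en-1-ol
Conditions: TBDPSCl (1 equiv), imidazole, 18 (3 equiv), DMF, 0 °C to rt
Reagents that add atoms: tert-butyl(chloro)diphenylsilane CC(C)(C)[Si](Cl)(c1ccccc1)c1ccccc1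
Why: Statistical monosilylation of the symmetrical diol used in excess gives the mono-ether.

Step 12
Reactants: 19 (2E)-4-[(tert-butyldiphenylsilyl)oxy]but-2-en-1-ol
Product: 20 [(2S,3S)-3-{[(tert-butyldiphenylsilyl)oxy]methyl}oxiran-2-yl]methanol
Conditions: Ti(OiPr)4 (10 mol%), L-(+)-diethyl tartrate (12 mol%), t-BuOOH, 4 Å MS, CH2Cl2, −20 °C
Reagents that add atoms: tert-butyl hydroperoxide CC(C)(C)OO
Why: Sharpless asymmetric epoxidation; the titanium–L-tartrate complex delivers oxygen to the face of the (E)-allylic alcohol that gives the (2S,3S)-epoxy alcohol, which fixes both epoxide carbons.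

Step 13
Reactants: 20 [(2S,3S)-3-{[(tert-butyldiphenylsilyl)oxy]methyl}oxiran-2-yl]methanol
Product: 21 (2R,3R)-4-[(tert-butyldiphenylsilyl)oxy]-3-methylbutane-1,2-diol
Conditions: Me3Al (3 equiv), hexane/CH2Cl2, 0 °C to rt
Reagents that add atoms: trimethylaluminium C[Al](C)C
Why: Alkoxide-directed opening of the 2,3-epoxy alcohol by Me3Al at the epoxide carbon remote from the hydroxymethyl group, with inversion, gives the anti 3-methyl-1,2-diol; this sets the methyl-bearing centre (future C2) and keeps the carbinol centre (future C3).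

Step 14
Reactants: 21 (2R,3R)-4-[(tert-butyldiphenylsilyl)oxy]-3-methylbutane-1,2-diol
Product: 23 tert-butyl{(2R)-2-[(2R)-oxiran-2-yl]propoxy}diphenylsilane, via primary tosylate 22 (not isolated)
Conditions: TsCl, Et3N, Bu2SnO (cat.), CH2Cl2, rt; then K2CO3, MeOH, rt
Reagents that add atoms: none
Why: Tin-acetal-catalysed sulfonylation of the primary hydroxyl and Williamson-type closure by the secondary alkoxide give the terminal epoxide with retention at the carbinol carbon.

Step 15
Reactants: 17 (5Z)-5-(5,5-dimethyl-3,4,5,6,7,8-hexahydronaphthalen-2(1H)-ylidene)pentan-2-one N,N-dimethylhydrazone; 23 tert-butyl{(2R)-2-[(2R)-oxiran-2-yl]propoxy}diphenylsilane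
Product: 25 (2R,3S,9Z)-1-[(tert-butyldiphenylsilyl)oxy]-9-(5,5-dimethyl-3,4,5,6,7,8-hexahydronaphthalen-2(1H)-ylidene)-3-hydroxy-2-methylnonan-6-one, via hydroxy hydrazone 24 (not isolated)
Conditions: LiN(i-Pr)2, THF, 0 °C (17); then 23, 0 °C to rt; then saturated aqueous oxalic acid, Et2O, rt
Reagents that add atoms: water O
Why: Second hydrazone alkylation: kinetic deprotonation of 17 at its methyl group and SN2 opening of epoxide 23 at the unsubstituted carbon form C4–C5 with the C3 carbinol configuration unchanged, and two-phase oxalic acid hydrolysis frees the C6 ketone.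

Step 16
Reactants: 25 (2R,3S,9Z)-1-[(tert-butyldiphenylsilyl)oxy]-9-(5,5-dimethyl-3,4,5,6,7,8-hexahydronaphthalen-2(1H)-ylidene)-3-hydroxy-2-methylnonan-6-one
Product: 26 (2R,3S,9Z)-1-[(tert-butyldiphenylsilyl)oxy]-9-(5,5-dimethyl-3,4,5,6,7,8-hexahydronaphthalen-2(1H)-ylidene)-2-methyl-6-oxononan-3-yl methanesulfonate
Conditions: MsCl, Et3N, CH2Cl2, −20 to 0 °C
Reagents that add atoms: methanesulfonyl chloride CS(=O)(=O)Cl
Why: Sulfonylation of the secondary alcohol with retention turns C3 into an SN2 electrophile.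

Step 17
Reactants: 26 (2R,3S,9Z)-1-[(tert-butyldiphenylsilyl)oxy]-9-(5,5-dimethyl-3,4,5,6,7,8-hexahydronaphthalen-2(1H)-ylidene)-2-methyl-6-oxononan-3-yl methanesulfonate
Product: 27 (2R,3S,9Z)-1-[(tert-butyldiphenylsilyl)oxy]-9-(5,5-dimethyl-3,4,5,6,7,8-hexahydronaphthalen-2(1H)-ylidene)-6,6-dimethoxy-2-methylnonan-3-yl methanesulfonate
Conditions: HC(OMe)3, MeOH, PPTS (cat.), 0 °C to rt; Et3N quench; used at once
Reagents that add atoms: trimethyl orthoformate COC(OC)OC
Why: Orthoformate-driven acid-catalysed ketalisation removes the enolisable C6 carbonyl before base is used and supplies the ketal from which the hydroperoxy ketal is made.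

Step 18
Reactants: 27 (2R,3S,9Z)-1-[(tert-butyldiphenylsilyl)oxy]-9-(5,5-dimethyl-3,4,5,6,7,8-hexahydronaphthalen-2(1H)-ylidene)-6,6-dimethoxy-2-methylnonan-3-yl methanesulfonate
Product: 29 tert-butyl{(2R)-2-[(3R)-6-[(3Z)-3-(5,5-dimethyl-3,4,5,6,7,8-hexahydronaphthalen-2(1H)-ylidene)propyl]-6-methoxy-1,2-dioxan-3-yl]propoxy}diphenylsilane (both C6 anomers), via hydroperoxy ketal 28 (not isolated)
Conditions: anhydrous H2O2 in Et2O, CSA (cat.), 0 °C; aqueous NaHCO3 wash; then KOtBu, 18-crown-6, THF, 0 °C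
Reagents that add atoms: hydrogen peroxide OO
Why: Acid-catalysed perhydrolysis (exchange of one ketal methoxy group for hydrogen peroxide) gives the C6 hydroperoxy ketal, whose potassium salt then displaces the C3 mesylate in an intramolecular 6-exo-tet SN2 alkylation that closes the 1,2-dioxane and inverts C3 from S to R.

Step 19
Reactants: 29 tert-butyl{(2R)-2-[(3R)-6-[(3Z)-3-(5,5-dimethyl-3,4,5,6,7,8-hexahydronaphthalen-2(1H)-ylidene)propyl]-6-methoxy-1,2-dioxan-3-yl]propoxy}diphenylsilane
Product: 30 tert-butyl{(2R)-2-[(3R,6S)-6-[(3Z)-3-(5,5-dimethyl-3,4,5,6,7,8-hexahydronaphthalen-2(1H)-ylidene)propyl]-6-methyl-1,2-dioxan-3-yl]propoxy}diphenylsilane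
Conditions: TMSOTf (1.1 equiv), Me3Al (3 equiv), CH2Cl2, −78 to −40 °C; aqueous NaHCO3 work-up
Reagents that add atoms: trimethylaluminium C[Al](C)C
Why: Proposed new method: TMSOTf should remove the exocyclic methoxy group of either anomer of 29 to give one six-membered peroxycarbenium ion, which Me3Al should capture at C6 by axial attack on the half-chair that keeps the branched C3 substituent pseudo-equatorial, so that methyl enters cis to the C3 side chain and the long chain stays equatorial (6S); the closest known reactions are the Lewis-acid-mediated substitution of peroxy ketals by allylsilanes and silyl enol ethers through peroxycarbenium ions and the Me3Al/TMSOTf C-methylation of cyclic ketals and lactol derivatives through oxocarbenium ions, and the new element is a methylaluminium nucleophile next to an O–O bond.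

Step 20
Reactants: 30 tert-butyl{(2R)-2-[(3R,6S)-6-[(3Z)-3-(5,5-dimethyl-3,4,5,6,7,8-hexahydronaphthalen-2(1H)-ylidene)propyl]-6-methyl-1,2-dioxan-3-yl]propoxy}diphenylsilane
Product: 31 (2R)-2-[(3R,6S)-6-[(3Z)-3-(5,5-dimethyl-3,4,5,6,7,8-hexahydronaphthalen-2(1H)-ylidene)propyl]-6-methyl-1,2-dioxan-3-yl]propan-1-ol
Conditions: Bu4NF, AcOH (1:1), THF, rt
Reagents that add atoms: none
Why: Fluoride cleaves the silyl ether, and the acetic acid buffer keeps the medium too weakly basic for Kornblum–DeLaMare cleavage at the C3–H of the peroxide.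

Step 21
Reactants: 31 (2R)-2-[(3R,6S)-6-[(3Z)-3-(5,5-dimethyl-3,4,5,6,7,8-hexahydronaphthalen-2(1H)-ylidene)propyl]-6-methyl-1,2-dioxan-3-yl]propan-1-ol
Product: 32 (2S)-2-[(3R,6S)-6-[(3Z)-3-(5,5-dimethyl-3,4,5,6,7,8-hexahydronaphthalen-2(1H)-ylidene)propyl]-6-methyl-1,2-dioxan-3-yl]propanoic acid
Conditions: TEMPO (cat.), PhI(OAc)2, MeCN/H2O, rt
Reagents that add atoms: water O
Why: TEMPO-catalysed oxidation with PhI(OAc)2 in aqueous acetonitrile takes the primary alcohol through the aldehyde hydrate to the acid under near-neutral conditions that should spare the peroxide, both alkenes and the C2 centre (whose descriptor changes from R to S only through the priority change at C1).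

**Compound list**

1 | 2,2-dimethylcyclohexanone | CC1(C)CCCCC1=O | starting material
2 | dimethyl carbonate | COC(=O)OC | starting material
3 | methyl 3,3-dimethyl-2-oxocyclohexane-1-carboxylate (racemic) | COC(=O)C1CCCC(C)(C)C1=O | intermediate
4 | methyl 3,3-dimethyl-2-{[(trifluoromethyl)sulfonyl]oxy}cyclohex-1-ene-1-carboxylate | COC(=O)C1=C(OS(=O)(=O)C(F)(F)F)C(C)(C)CCC1 | intermediate
5 | (4-bromobut-1-yn-1-yl)trimethylsilane | C[Si](C)(C)C#CCCBr | starting material
6 | [4-(trimethylsilyl)but-3-yn-1-yl]zinc bromide | C[Si](C)(C)C#CCC[Zn]Br | intermediate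
7 | methyl 3,3-dimethyl-2-[4-(trimethylsilyl)but-3-yn-1-yl]cyclohex-1-ene-1-carboxylate | COC(=O)C1=C(CCC#C[Si](C)(C)C)C(C)(C)CCC1 | intermediate
8 | {3,3-dimethyl-2-[4-(trimethylsilyl)but-3-yn-1-yl]cyclohex-1-en-1-yl}methanol | OCC1=C(CCC#C[Si](C)(C)C)C(C)(C)CCC1 | intermediate
9 | [2-(but-3-yn-1-yl)-3,3-dimethylcyclohex-1-en-1-yl]methanol | OCC1=C(CCC#C)C(C)(C)CCC1 | intermediate
10 | [2-(but-3-yn-1-yl)-3,3-dimethylcyclohex-1-en-1-yl]methyl acetate | CC(=O)OCC1=C(CCC#C)C(C)(C)CCC1 | intermediate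
11 | carbon monoxide | [C-]#[O+] | starting material
12 | methanol | CO | starting material
13 | methyl (2Z)-2-(5,5-dimethyl-3,4,5,6,7,8-hexahydronaphthalen-2(1H)-ylidene)acetate | COC(=O)/C=C1/CCC2=C(CCCC2(C)C)C1 | intermediate
14 | (2Z)-2-(5,5-dimethyl-3,4,5,6,7,8-hexahydronaphthalen-2(1H)-ylidene)ethan-1-ol | OC/C=C1/CCC2=C(CCCC2(C)C)C1 | intermediate
15 | (2Z)-2-(2-bromoethylidene)-5,5-dimethyl-1,2,3,4,5,6,7,8-octahydronaphthalene | BrC/C=C1/CCC2=C(CCCC2(C)C)C1 | intermediate
16 | acetone N,N-dimethylhydrazone | CC(C)=NN(C)C | starting material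
17 | (5Z)-5-(5,5-dimethyl-3,4,5,6,7,8-hexahydronaphthalen-2(1H)-ylidene)pentan-2-one N,N-dimethylhydrazone | CC(=NN(C)C)CC/C=C1/CCC2=C(CCCC2(C)C)C1 | intermediate
18 | (2E)-but-2-ene-1,4-diol | OC/C=C/CO | starting material
19 | (2E)-4-[(tert-butyldiphenylsilyl)oxy]but-2-en-1-ol | OC/C=C/CO[Si](c1ccccc1)(c2ccccc2)C(C)(C)C | intermediate
20 | [(2S,3S)-3-{[(tert-butyldiphenylsilyl)oxy]methyl}oxiran-2-yl]methanol | OC[C@@H]1O[C@H]1CO[Si](c2ccccc2)(c3ccccc3)C(C)(C)C | intermediate
21 | (2R,3R)-4-[(tert-butyldiphenylsilyl)oxy]-3-methylbutane-1,2-diol | OC[C@H](O)[C@H](C)CO[Si](c1ccccc1)(c2ccccc2)C(C)(C)C | intermediate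
22 | (2R,3R)-4-[(tert-butyldiphenylsilyl)oxy]-2-hydroxy-3-methylbutyl 4-methylbenzenesulfonate | Cc1ccc(cc1)S(=O)(=O)OC[C@H](O)[C@H](C)CO[Si](c2ccccc2)(c3ccccc3)C(C)(C)C | intermediate
23 | tert-butyl{(2R)-2-[(2R)-oxiran-2-yl]propoxy}diphenylsilane | C1O[C@@H]1[C@H](C)CO[Si](c2ccccc2)(c3ccccc3)C(C)(C)C | intermediate
24 | (2R,3S,9Z)-1-[(tert-butyldiphenylsilyl)oxy]-9-(5,5-dimethyl-3,4,5,6,7,8-hexahydronaphthalen-2(1H)-ylidene)-3-hydroxy-2-methylnonan-6-one N,N-dimethylhydrazone | CN(C)N=C(CC/C=C1/CCC2=C(CCCC2(C)C)C1)CC[C@H](O)[C@H](C)CO[Si](c3ccccc3)(c4ccccc4)C(C)(C)C | intermediate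
25 | (2R,3S,9Z)-1-[(tert-butyldiphenylsilyl)oxy]-9-(5,5-dimethyl-3,4,5,6,7,8-hexahydronaphthalen-2(1H)-ylidene)-3-hydroxy-2-methylnonan-6-one | O=C(CC/C=C1/CCC2=C(CCCC2(C)C)C1)CC[C@H](O)[C@H](C)CO[Si](c3ccccc3)(c4ccccc4)C(C)(C)C | intermediate
26 | (2R,3S,9Z)-1-[(tert-butyldiphenylsilyl)oxy]-9-(5,5-dimethyl-3,4,5,6,7,8-hexahydronaphthalen-2(1H)-ylidene)-2-methyl-6-oxononan-3-yl methanesulfonate | O=C(CC/C=C1/CCC2=C(CCCC2(C)C)C1)CC[C@H](OS(C)(=O)=O)[C@H](C)CO[Si](c3ccccc3)(c4ccccc4)C(C)(C)C | intermediate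
27 | (2R,3S,9Z)-1-[(tert-butyldiphenylsilyl)oxy]-9-(5,5-dimethyl-3,4,5,6,7,8-hexahydronaphthalen-2(1H)-ylidene)-6,6-dimethoxy-2-methylnonan-3-yl methanesulfonate | COC(OC)(CC/C=C1/CCC2=C(CCCC2(C)C)C1)CC[C@H](OS(C)(=O)=O)[C@H](C)CO[Si](c3ccccc3)(c4ccccc4)C(C)(C)C | intermediate
28 | (2R,3S,9Z)-1-[(tert-butyldiphenylsilyl)oxy]-9-(5,5-dimethyl-3,4,5,6,7,8-hexahydronaphthalen-2(1H)-ylidene)-6-hydroperoxy-6-methoxy-2-methylnonan-3-yl methanesulfonate (both C6 epimers) | COC(OO)(CC/C=C1/CCC2=C(CCCC2(C)C)C1)CC[C@H](OS(C)(=O)=O)[C@H](C)CO[Si](c3ccccc3)(c4ccccc4)C(C)(C)C | intermediate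
29 | tert-butyl{(2R)-2-[(3R)-6-[(3Z)-3-(5,5-dimethyl-3,4,5,6,7,8-hexahydronaphthalen-2(1H)-ylidene)propyl]-6-methoxy-1,2-dioxan-3-yl]propoxy}diphenylsilane (both C6 anomers) | COC1(CC/C=C2/CCC3=C(CCCC3(C)C)C2)CC[C@@H](OO1)[C@H](C)CO[Si](c4ccccc4)(c5ccccc5)C(C)(C)C | intermediate
30 | tert-butyl{(2R)-2-[(3R,6S)-6-[(3Z)-3-(5,5-dimethyl-3,4,5,6,7,8-hexahydronaphthalen-2(1H)-ylidene)propyl]-6-methyl-1,2-dioxan-3-yl]propoxy}diphenylsilane | C[C@]1(CC/C=C2/CCC3=C(CCCC3(C)C)C2)CC[C@@H](OO1)[C@H](C)CO[Si](c4ccccc4)(c5ccccc5)C(C)(C)C | intermediate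
31 | (2R)-2-[(3R,6S)-6-[(3Z)-3-(5,5-dimethyl-3,4,5,6,7,8-hexahydronaphthalen-2(1H)-ylidene)propyl]-6-methyl-1,2-dioxan-3-yl]propan-1-ol | C[C@]1(CC/C=C2/CCC3=C(CCCC3(C)C)C2)CC[C@@H](OO1)[C@H](C)CO | intermediate
32 | (2S)-2-[(3R,6S)-6-[(3Z)-3-(5,5-dimethyl-3,4,5,6,7,8-hexahydronaphthalen-2(1H)-ylidene)propyl]-6-methyl-1,2-dioxan-3-yl]propanoic acid | C[C@H](C(=O)O)[C@H]1CC[C@](C)(CC/C=C2/CCC3=C(CCCC3(C)C)C2)OO1 | target

**Step count**

Total step count: 21. Longest linear sequence: 17 steps (steps 1–10 and 15–21); the epoxide branch (steps 11–14) joins at step 15.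

**Steps most likely to fail**

1. Step 19 (the proposed new method). The methyl group may be transferred from aluminium to a peroxide oxygen, the O–O bond may be reduced, the peroxycarbenium ion may fragment, or the facial selectivity at C6 may be weak. The fallback uses known chemistry, leaves the route at hydroxy ketone 25 and rejoins it at dioxane 30. Wittig methylenation of 25 (Ph3P=CH2 in excess, THF, 0 °C) should give (2R,3S,9Z)-1-[(tert-butyldiphenylsilyl)oxy]-9-(5,5-dimethyl-3,4,5,6,7,8-hexahydronaphthalen-2(1H)-ylidene)-2-methyl-6-methylidenenonan-3-ol F1. Mesylation (MsCl, Et3N) should give the corresponding nonan-3-yl methanesulfonate F2. Mukaiyama–Isayama hydroperoxysilylation (Co(acac)2, O2, Et3SiH, ClCH2CH2Cl/EtOH), in which the 1,1-disubstituted alkene should react ahead of the tri- and tetrasubstituted ones, should give the tertiary C6 triethylsilyl peroxide F3 as both C6 epimers. Bu4NF should then free the peroxide anion, which closes onto the C3 mesylate by 6-exo SN2 with inversion to give 30 together with its C6 epimer, to be separated by chromatography. This fallback keeps C2 and C3 and gives up control at C6.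

2. Step 7 (the key step). The allylpalladium may be captured by CO and methanol or lose a β-hydrogen before the alkyne inserts, or the vinylpalladium may be protonated before CO inserts. The fallback leaves the route at alkynol 9 and rejoins it at ester 13. Double deprotonation (n-BuLi, 2 equiv, THF, −78 °C) and trapping with methyl chloroformate should give methyl 5-(2-{[(methoxycarbonyl)oxy]methyl}-6,6-dimethylcyclohex-1-en-1-yl)pent-2-ynoate F4. Anti hydroiodination (NaI, AcOH, 70 °C) should give methyl (2Z)-3-iodo-5-(2-{[(methoxycarbonyl)oxy]methyl}-6,6-dimethylcyclohex-1-en-1-yl)pent-2-enoate F5, with iodine cis to the ester. Nickel-catalysed intramolecular reductive allyl–vinyl coupling (NiCl2(dme), 2,2′-bipyridine, Zn dust, DMA, rt) should replace iodine by the allylic CH2 with retention and close ring B to 13. Here the alkene geometry is written by anti addition of HI and not by syn carbopalladation.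

3. Step 18. The ketal may exchange twice to the geminal dihydroperoxide, the mesylate may be lost by E2 elimination or displaced by a ketal oxygen, or the product may undergo base-induced Kornblum–DeLaMare cleavage. The fallback leaves the route at ketal 27 and rejoins it at peroxy ketal 29, and it reverses the roles of C3 and C6. Intermolecular SN2 displacement of the mesylate by 2-methoxyprop-2-yl hydroperoxide (CsOH·H2O, DMF, 0 °C) should give, with inversion, tert-butyl{[(2R,3R,9Z)-9-(5,5-dimethyl-3,4,5,6,7,8-hexahydronaphthalen-2(1H)-ylidene)-6,6-dimethoxy-3-[(2-methoxypropan-2-yl)peroxy]-2-methylnonyl]oxy}diphenylsilane F6. PPTS in MeOH should remove the 2-methoxyprop-2-yl group to give the free C3 hydroperoxide F7, which closes on the C6 dimethyl ketal by transketalisation to give 29.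

Further compounds
F1 | step 19 | (2R,3S,9Z)-1-[(tert-butyldiphenylsilyl)oxy]-9-(5,5-dimethyl-3,4,5,6,7,8-hexahydronaphthalen-2(1H)-ylidene)-2-methyl-6-methylidenenonan-3-ol | C=C(CC/C=C1/CCC2=C(CCCC2(C)C)C1)CC[C@H](O)[C@H](C)CO[Si](c3ccccc3)(c4ccccc4)C(C)(C)C
F2 | step 19 | (2R,3S,9Z)-1-[(tert-butyldiphenylsilyl)oxy]-9-(5,5-dimethyl-3,4,5,6,7,8-hexahydronaphthalen-2(1H)-ylidene)-2-methyl-6-methylidenenonan-3-yl methanesulfonate | C=C(CC/C=C1/CCC2=C(CCCC2(C)C)C1)CC[C@H](OS(C)(=O)=O)[C@H](C)CO[Si](c3ccccc3)(c4ccccc4)C(C)(C)C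
F3 | step 19 | (2R,3S,9Z)-1-[(tert-butyldiphenylsilyl)oxy]-9-(5,5-dimethyl-3,4,5,6,7,8-hexahydronaphthalen-2(1H)-ylidene)-2,6-dimethyl-6-[(triethylsilyl)peroxy]nonan-3-yl methanesulfonate (both C6 epimers) | CC[Si](CC)(CC)OOC(C)(CC/C=C1/CCC2=C(CCCC2(C)C)C1)CC[C@H](OS(C)(=O)=O)[C@H](C)CO[Si](c3ccccc3)(c4ccccc4)C(C)(C)C
F4 | step 7 | methyl 5-(2-{[(methoxycarbonyl)oxy]methyl}-6,6-dimethylcyclohex-1-en-1-yl)pent-2-ynoate | COC(=O)OCC1=C(CCC#CC(=O)OC)C(C)(C)CCC1
F5 | step 7 | methyl (2Z)-3-iodo-5-(2-{[(methoxycarbonyl)oxy]methyl}-6,6-dimethylcyclohex-1-en-1-yl)pent-2-enoate | COC(=O)OCC1=C(CC/C(I)=C/C(=O)OC)C(C)(C)CCC1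
F6 | step 18 | tert-butyl{[(2R,3R,9Z)-9-(5,5-dimethyl-3,4,5,6,7,8-hexahydronaphthalen-2(1H)-ylidene)-6,6-dimethoxy-3-[(2-methoxypropan-2-yl)peroxy]-2-methylnonyl]oxy}diphenylsilane | COC(OC)(CC/C=C1/CCC2=C(CCCC2(C)C)C1)CC[C@@H](OOC(C)(C)OC)[C@H](C)CO[Si](c3ccccc3)(c4ccccc4)C(C)(C)C
F7 | step 18 | tert-butyl{[(2R,3R,9Z)-9-(5,5-dimethyl-3,4,5,6,7,8-hexahydronaphthalen-2(1H)-ylidene)-3-hydroperoxy-6,6-dimethoxy-2-methylnonyl]oxy}diphenylsilane | COC(OC)(CC/C=C1/CCC2=C(CCCC2(C)C)C1)CC[C@@H](OO)[C@H](C)CO[Si](c3ccccc3)(c4ccccc4)C(C)(C)C
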